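**Plan**

1. Retrosynthesis: the bridging hemiketal bond C4–O(2′) is opened to a 2′,6′-dihydroxyflavanone. The dimethylpyran ring is cut at C6–C and O7–C back to 3-methylbut-2-enal. Ring A is then cut at C4a–C5 and C8–C8a.
2. Enabling feature (flavanone numbering): ring A carries OMe on C5, H on C6, O on C7 and prenyl on C8. A 4-prenyl-1,1-dimethoxy-3-silyloxybutadiene lays down exactly this pattern across the C4a–C8a bond, which is the enone C=C of a 2-aryl-2,3-dihydropyran-4-one (ring C).
3. Forward order: ring C by hetero-Diels–Alder reaction of the MOM-protected aldehyde; a sulfinyl group on C5 of the pyranone; ring A by Diels–Alder addition and aromatisation; the dimethylpyran ring by annulation at C6/O7; the hemiketal ring on MOM removal. The diene is made in three steps and joined convergently.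
4. Leaving group: in the cycloadduct the group on C4a and the hydrogen on C8a are cis, and that hydrogen is not acidic. A sulfoxide, which leaves by thermal syn-elimination and also activates the enone, is therefore used rather than a halide.
5. Stereochemistry: C2 (R) is set by the chiral Lewis acid in the hetero-Diels–Alder step and carried through. C4 (R) follows from C2, because the hemiketal bridge can close only cis to the aryl group.

Key step: step 8

Assumption: the catalyst (R,R)-(salen)CrBF4 [salen = dianion of N,N′-bis(3,5-di-tert-butylsalicylidene)-(1R,2R)-cyclohexane-1,2-diamine] is taken to give the (R)-dihydropyranone from the hindered dialkoxybenzaldehyde, as expected for simple aryl aldehydes. Should the first run show the opposite sense, the (S,S)-catalyst is used and nothing else changes.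

**Route**

Step 1
Reactants: 1 2,6-dihydroxybenzaldehyde
Product: 2 2,6-bis(methoxymethoxy)benzaldehyde
Conditions: MOMCl (3 equiv), i-Pr2NEt, CH2Cl2, 0 °C → rt
Reagents that add atoms: chloromethyl methyl ether, COCCl
Why: MOM ether formation (O-alkylation of both phenols by the chloromethyl ether) should proceed with excess reagent despite the hydrogen bonds to the aldehyde, which itself has no enolisable position.

Step 2
Reactants: 2 2,6-bis(methoxymethoxy)benzaldehyde; 3 (E)-1-methoxy-3-(trimethylsilyloxy)buta-1,3-diene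
Product: 5 (2R)-2-[2,6-bis(methoxymethoxy)phenyl]-2,3-dihydro-4H-pyran-4-one, via silyloxy dihydropyran cycloadduct 4 (not isolated)
Conditions: (R,R)-(salen)CrBF4 (5 mol %), 4 Å MS, t-BuOMe, −30 → 0 °C; then TFA (cat.), CH2Cl2, 0 °C
Reagents that add atoms: none
Why: Chiral-Lewis-acid-catalysed hetero-Diels–Alder reaction, in which the chromium centre binds the aldehyde and the salen ligand shields one carbonyl face so that C2 is set as R, followed by acid-catalysed loss of methoxytrimethylsilane from the cycloadduct under conditions mild enough for the MOM ethers.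

Step 3
Reactants: 5 (2R)-2-[2,6-bis(methoxymethoxy)phenyl]-2,3-dihydro-4H-pyran-4-one
Product: 6 (2R)-2-[2,6-bis(methoxymethoxy)phenyl]-5-(phenylthio)-2,3-dihydro-4H-pyran-4-one
Conditions: PhSH, NCS, CH2Cl2, 0 °C; then 5, 2,6-lutidine, −78 → 0 °C
Reagents that add atoms: benzenesulfenyl chloride, ClSc1ccccc1, made in the flask from benzenethiol, Sc1ccccc1, and N-chlorosuccinimide, O=C1CCC(=O)N1Cl
Why: Electrophilic α-sulfenylation of a β-alkoxy enone (vinylogous ester) should occur at C5, the enol-ether carbon, faster than on the dialkoxyarene at low temperature, with lutidine removing the C5 proton to restore the enone.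

Step 4
Reactants: 6 (2R)-2-[2,6-bis(methoxymethoxy)phenyl]-5-(phenylthio)-2,3-dihydro-4H-pyran-4-one
Product: 7 (2R)-2-[2,6-bis(methoxymethoxy)phenyl]-5-(phenylsulfinyl)-2,3-dihydro-4H-pyran-4-one (both sulfur epimers)
Conditions: mCPBA (1.0 equiv), CH2Cl2, −78 → −40 °C
Reagents that add atoms: 3-chloroperbenzoic acid, OOC(=O)c1cccc(Cl)c1
Why: Sulfide-to-sulfoxide oxidation with one equivalent of peracid at low temperature should stop at the sulfoxide and spare the electron-poor push–pull alkene; the sulfur configuration is immaterial because the group is expelled in step 8.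

Step 5
Reactants: 8 5-methylhex-4-enoic acid
Product: 9 5-methylhex-4-enoyl chloride
Conditions: (COCl)2, DMF (cat.), CH2Cl2, 0 °C → rt
Reagents that add atoms: oxalyl chloride, O=C(Cl)C(=O)Cl
Why: Acid chloride formation through the chloroiminium (Vilsmeier-type) intermediate is standard for alkenoic acids, and the crude chloride is used directly.

Step 6
Reactants: 9 5-methylhex-4-enoyl chloride; 10 1,1-dimethoxyethene
Product: 11 1,1-dimethoxy-7-methylocta-1,6-dien-3-one
Conditions: 10 (2.2 equiv), Et2O, 0 °C → rt
Reagents that add atoms: none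
Why: C-Acylation of the ketene acetal by the acid chloride gives the β,β-dimethoxy enone, with the second equivalent of ketene acetal taking up the hydrogen chloride as methyl acetate and chloromethane so that no amine base is present to form a ketene.

Step 7
Reactants: 11 1,1-dimethoxy-7-methylocta-1,6-dien-3-one
Product: 12 (3Z)-1,1-dimethoxy-7-methyl-3-(trimethylsilyloxy)octa-1,3,6-triene
Conditions: TMSOTf, Et3N, Et2O, 0 °C
Reagents that add atoms: trimethylsilyl trifluoromethanesulfonate, C[Si](C)(C)OS(=O)(=O)C(F)(F)F
Why: Soft enolisation (silyl enol ether formation) at the α′-methylene should give mainly the Z-configured dienol ether, which places the prenyl-bearing CH2 on the outside of the s-cis diene.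

Step 8
Reactants: 7 (2R)-2-[2,6-bis(methoxymethoxy)phenyl]-5-(phenylsulfinyl)-2,3-dihydro-4H-pyran-4-one; 12 (3Z)-1,1-dimethoxy-7-methyl-3-(trimethylsilyloxy)octa-1,3,6-triene
Product: 15 (2R)-2-[2,6-bis(methoxymethoxy)phenyl]-7-hydroxy-5-methoxy-8-(3-methylbut-2-en-1-yl)chroman-4-one, via sulfinyl cycloadduct 13 (not isolated), via dimethoxy cyclohexadiene 14 (not isolated)
Conditions: 12 (2.5 equiv), toluene, 80 °C; then 0.5 M aq. HCl, THF, 0 °C
Reagents that add atoms: none
Why: Proposed new method: the electron-rich ketene-acetal diene 12 should add across the C5=C6 bond of the push–pull sulfinyl enone 7, its prenyl-bearing terminus bonding to C6 (the future C8a) and its acetal carbon to C5 (the future C4a), either as a concerted asynchronous [4+2] cycloaddition or as Michael addition followed by 6-exo-trig closure of the sulfinyl enolate onto the dimethoxycarbenium ion. The closest known reaction type is the Diels–Alder and sulfoxide-elimination benzannulation of 1,1-dialkoxy-3-silyloxy dienes with sulfinyl quinones and 2-sulfinyl cycloalkenones, which has not been shown on a 5-sulfinyl-2,3-dihydropyran-4-one. Ring A is the only ring formed and it closes by intermolecular [4+2] cycloaddition. In adduct 13 the sulfinyl group on C4a and the hydrogen on C8a are necessarily cis, so thermal syn-elimination of benzenesulfenic acid should give 14 without base, and dilute acid then removes methanol across C5/C8 and the silyl group to leave the C7 phenol. No new stereocentre survives, since the three sp3 centres of 13 and the sulfur centre vanish on aromatisation, and C2 is untouched because its bond to the ring oxygen is never broken. The selectivity needed is regiochemical and is secured by the dienophile itself, whose C6 is the one carbon conjugated to both acceptors on C5, matched to the diene, whose nucleophilic carbon is the silyl enol ether terminus.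

Step 9
Reactants: 15 (2R)-2-[2,6-bis(methoxymethoxy)phenyl]-7-hydroxy-5-methoxy-8-(3-methylbut-2-en-1-yl)chroman-4-one; 16 3-methylbut-2-enal
Product: 18 (2R)-2-[2,6-bis(methoxymethoxy)phenyl]-5-methoxy-8,8-dimethyl-10-(3-methylbut-2-en-1-yl)-2,3-dihydro-4H,8H-pyrano[3,2-g]chromen-4-one, via ortho-quinone methide 17 (not isolated)
Conditions: 16 (2 equiv), ethylenediammonium diacetate (20 mol %), toluene, 70 °C
Reagents that add atoms: none
Why: Knoevenagel-type condensation at C6, the only free position ortho to the only free phenol, gives an ortho-quinone methide that closes by oxa-6π electrocyclisation, and the weakly buffered amine salt at moderate temperature is chosen to avoid retro-oxa-Michael opening of ring C.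

Step 10
Reactants: 18 (2R)-2-[2,6-bis(methoxymethoxy)phenyl]-5-methoxy-8,8-dimethyl-10-(3-methylbut-2-en-1-yl)-2,3-dihydro-4H,8H-pyrano[3,2-g]chromen-4-one
Product: 20 the target hemiketal (2R,4R in flavan numbering), via dihydroxyflavanone 19 (not isolated)
Conditions: 2 M aq. HCl, THF/i-PrOH, 40 °C
Reagents that add atoms: none
Why: Acid-catalysed acetal hydrolysis frees both phenols, and the 2′-hydroxyl then adds to the C4 ketone (unchelated, since C5 carries OMe) in an intramolecular hemiketalisation that is possible only on the face cis to the C2 aryl group, so C4 is set as R by C2 under thermodynamic control.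

**Compound list**

1 | 2,6-dihydroxybenzaldehyde | O=Cc1c(O)cccc1O | starting material
2 | 2,6-bis(methoxymethoxy)benzaldehyde | O=Cc1c(OCOC)cccc1OCOC | intermediate
3 | (E)-1-methoxy-3-(trimethylsilyloxy)buta-1,3-diene | CO/C=C/C(=C)O[Si](C)(C)C | starting material
4 | (6R)-6-[2,6-bis(methoxymethoxy)phenyl]-2-methoxy-4-(trimethylsilyloxy)-5,6-dihydro-2H-pyran (acetal carbon unassigned) | COC1C=C(O[Si](C)(C)C)C[C@H](c2c(OCOC)cccc2OCOC)O1 | intermediate
5 | (2R)-2-[2,6-bis(methoxymethoxy)phenyl]-2,3-dihydro-4H-pyran-4-one | O=C1C[C@H](c2c(OCOC)cccc2OCOC)OC=C1 | intermediate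
6 | (2R)-2-[2,6-bis(methoxymethoxy)phenyl]-5-(phenylthio)-2,3-dihydro-4H-pyran-4-one | O=C1C[C@H](c2c(OCOC)cccc2OCOC)OC=C1Sc1ccccc1 | intermediate
7 | (2R)-2-[2,6-bis(methoxymethoxy)phenyl]-5-(phenylsulfinyl)-2,3-dihydro-4H-pyran-4-one (both sulfur epimers) | O=C1C[C@H](c2c(OCOC)cccc2OCOC)OC=C1S(=O)c1ccccc1 | intermediate
8 | 5-methylhex-4-enoic acid | CC(C)=CCCC(=O)O | starting material
9 | 5-methylhex-4-enoyl chloride | CC(C)=CCCC(=O)Cl | intermediate
10 | 1,1-dimethoxyethene | C=C(OC)OC | starting material
11 | 1,1-dimethoxy-7-methylocta-1,6-dien-3-one | COC(OC)=CC(=O)CCC=C(C)C | intermediate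
12 | (3Z)-1,1-dimethoxy-7-methyl-3-(trimethylsilyloxy)octa-1,3,6-triene | COC(OC)=C/C(O[Si](C)(C)C)=C/CC=C(C)C | intermediate
13 | (2R)-2-[2,6-bis(methoxymethoxy)phenyl]-5,5-dimethoxy-8-(3-methylbut-2-en-1-yl)-4a-(phenylsulfinyl)-7-(trimethylsilyloxy)-2,3,4a,5,8,8a-hexahydro-4H-chromen-4-one (C4a, C8, C8a and sulfur unassigned) | O=C1C[C@H](c2c(OCOC)cccc2OCOC)OC2C(CC=C(C)C)C(O[Si](C)(C)C)=CC(OC)(OC)C12S(=O)c1ccccc1 | intermediate
14 | (2R)-2-[2,6-bis(methoxymethoxy)phenyl]-5,5-dimethoxy-8-(3-methylbut-2-en-1-yl)-7-(trimethylsilyloxy)-2,3,5,8-tetrahydro-4H-chromen-4-one (C8 unassigned) | O=C1C[C@H](c2c(OCOC)cccc2OCOC)OC2=C1C(OC)(OC)C=C(O[Si](C)(C)C)C2CC=C(C)C | intermediate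
15 | (2R)-2-[2,6-bis(methoxymethoxy)phenyl]-7-hydroxy-5-methoxy-8-(3-methylbut-2-en-1-yl)chroman-4-one | O=C1C[C@H](c2c(OCOC)cccc2OCOC)Oc2c1c(OC)cc(O)c2CC=C(C)C | intermediate
16 | 3-methylbut-2-enal | CC(C)=CC=O | starting material
17 | (2R)-2-[2,6-bis(methoxymethoxy)phenyl]-5-methoxy-6-(3-methylbut-2-en-1-ylidene)-8-(3-methylbut-2-en-1-yl)-2,3-dihydro-4H-chromene-4,7(6H)-dione | O=C1C[C@H](c2c(OCOC)cccc2OCOC)OC2=C(CC=C(C)C)C(=O)C(=CC=C(C)C)C(OC)=C12 | intermediate
18 | (2R)-2-[2,6-bis(methoxymethoxy)phenyl]-5-methoxy-8,8-dimethyl-10-(3-methylbut-2-en-1-yl)-2,3-dihydro-4H,8H-pyrano[3,2-g]chromen-4-one | O=C1C[C@H](c2c(OCOC)cccc2OCOC)Oc2c1c(OC)c1C=CC(C)(C)Oc1c2CC=C(C)C | intermediate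
19 | (2R)-2-(2,6-dihydroxyphenyl)-5-methoxy-8,8-dimethyl-10-(3-methylbut-2-en-1-yl)-2,3-dihydro-4H,8H-pyrano[3,2-g]chromen-4-one | O=C1C[C@H](c2c(O)cccc2O)Oc2c1c(OC)c1C=CC(C)(C)Oc1c2CC=C(C)C | intermediate
20 | bridged hemiketal of 19 in which the 2′-oxygen of ring B is bonded to C4 and C4 carries the free hydroxyl, (2R,4R) in flavan numbering | COc1c2c(c(CC=C(C)C)c3c1[C@@]1(O)C[C@@H](O3)c3c(O)cccc3O1)OC(C)(C)C=C2 | target

**Count and risks**

Total steps: 10. Longest linear sequence: 7 steps (steps 1, 2, 3, 4, 8, 9, 10); the diene arm (steps 5–7) joins at step 8.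

Step 8 (cycloaddition and aromatisation). The push–pull sulfinyl enone may be too weak an acceptor, so that the acid-sensitive diene is lost to hydrolysis or to silyl transfer onto the sulfoxide oxygen before it adds. The adduct may also open ring C by β-elimination of the C8a oxygen instead of aromatising. The fallback uses known chemistry: ring A is brought in ready-made and ring C is closed last. It sets out from aldehyde 2. Commercial 1-(2,4-dihydroxy-6-methoxyphenyl)ethan-1-one is C-prenylated between its two hydroxyls (1-bromo-3-methylbut-2-ene, aq. KOH, 0 °C, with separation from the C5 isomer) to 1-[2,4-dihydroxy-6-methoxy-3-(3-methylbut-2-en-1-yl)phenyl]ethan-1-one F1. Claisen–Schmidt condensation of this ketone with 2 (KOH, EtOH, rt) should give the chalcone (E)-3-[2,6-bis(methoxymethoxy)phenyl]-1-[2,4-dihydroxy-6-methoxy-3-(3-methylbut-2-en-1-yl)phenyl]prop-2-en-1-one F2. Oxa-Michael cyclisation (NaOAc, EtOH, reflux) should then give racemic 2-[2,6-bis(methoxymethoxy)phenyl]-7-hydroxy-5-methoxy-8-(3-methylbut-2-en-1-yl)chroman-4-one F3. Chromatography on a chiral stationary phase would separate 15 from its (2S)-enantiomer F4, and the route is rejoined at 15.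

Step 2 (enantioselective hetero-Diels–Alder reaction). Turnover may be poor with the doubly ortho-substituted, electron-rich aldehyde, and facial discrimination may suffer because the MOM oxygens can chelate the Lewis acid. The fallback sets out from 2 and 3. An achiral lanthanide catalyst (Eu(fod)3, CHCl3, rt) should give racemic 6-[2,6-bis(methoxymethoxy)phenyl]-2-methoxy-4-(trimethylsilyloxy)-5,6-dihydro-2H-pyran F5. Catalytic TFA converts this into racemic 2-[2,6-bis(methoxymethoxy)phenyl]-2,3-dihydro-4H-pyran-4-one F6. Preparative chromatography on a chiral stationary phase separates 5 from the (2S)-enantiomer F7, and the route is rejoined at 5.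

Step 9 (chromene annulation). Enantiopurity may erode through reversible amine-induced opening of ring C (retro-oxa-Michael to the chalcone), and condensation may be slow because the phenol is deactivated by the para acyl group. The fallback sets out from 15 and 16 and uses a boron-templated, ortho-specific condensation under carboxylic acid catalysis (PhB(OH)2, propionic acid (cat.), toluene, reflux with water removal). This should form the benzodioxaborin in which O7 and the new benzylic carbon on C6 are bridged by B–Ph, F8. Heating fragments it to the ortho-quinone methide 17, which electrocyclises, and the route is rejoined at 18.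

**Further compounds**

F1 | step 8 | 1-[2,4-dihydroxy-6-methoxy-3-(3-methylbut-2-en-1-yl)phenyl]ethan-1-one | CC(=O)c1c(OC)cc(O)c(CC=C(C)C)c1O
F2 | step 8 | (E)-3-[2,6-bis(methoxymethoxy)phenyl]-1-[2,4-dihydroxy-6-methoxy-3-(3-methylbut-2-en-1-yl)phenyl]prop-2-en-1-one | COCOc1cccc(OCOC)c1/C=C/C(=O)c1c(OC)cc(O)c(CC=C(C)C)c1O
F3 | step 8 | racemic 2-[2,6-bis(methoxymethoxy)phenyl]-7-hydroxy-5-methoxy-8-(3-methylbut-2-en-1-yl)chroman-4-one | O=C1CC(c2c(OCOC)cccc2OCOC)Oc2c1c(OC)cc(O)c2CC=C(C)C
F4 | step 8 | (2S)-2-[2,6-bis(methoxymethoxy)phenyl]-7-hydroxy-5-methoxy-8-(3-methylbut-2-en-1-yl)chroman-4-one | O=C1C[C@@H](c2c(OCOC)cccc2OCOC)Oc2c1c(OC)cc(O)c2CC=C(C)C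
F5 | step 2 | racemic 6-[2,6-bis(methoxymethoxy)phenyl]-2-methoxy-4-(trimethylsilyloxy)-5,6-dihydro-2H-pyran | COC1C=C(O[Si](C)(C)C)CC(c2c(OCOC)cccc2OCOC)O1
F6 | step 2 | racemic 2-[2,6-bis(methoxymethoxy)phenyl]-2,3-dihydro-4H-pyran-4-one | O=C1CC(c2c(OCOC)cccc2OCOC)OC=C1
F7 | step 2 | (2S)-2-[2,6-bis(methoxymethoxy)phenyl]-2,3-dihydro-4H-pyran-4-one | O=C1C[C@@H](c2c(OCOC)cccc2OCOC)OC=C1
F8 | step 9 | 2-phenyl-1,3,2-dioxaborinine fused at C6/C7 of 15 through O7–B(Ph)–O–CH(CH=CMe2)–C6 (new benzylic centre unassigned) | O=C1C[C@H](c2c(OCOC)cccc2OCOC)Oc2c1c(OC)c1C(C=C(C)C)OB(c3ccccc3)Oc1c2CC=C(C)C
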